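**Plan**

- Retrosynthesis: the methyl ester is traced back (C(=O)–OMe) to a ring C lactone on O7. Ring C is cut at C8–C(benzylic) and O7–C(lactol) into a chromanone and (E)-hex-2-enal. Ring A is cut at C4a–C5 and C8–C8a into a 5-sulfinyl dihydropyranone and a prenylated 1-methoxy-1,3-bis(silyloxy)diene. Ring B is cut at C2–C3 and O1–C8a into acetaldehyde and a 1-methoxy-3-silyloxypenta-1,3-diene.
- Forward: ring B is made first by hetero-Diels–Alder reaction, C4a is armed as a sulfoxide, ring A is annulated by Diels–Alder reaction and aromatisation, ring C is grown on C8/O7 as a lactol and oxidised, and methanolysis of ring C lays open the hexanoate chain.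
- Enabling feature: in ring B the atoms O1–C2(Me)–C3(Me)–C4(=O)–C4a=C8a form a 2,3-cis-dimethyl-2,3-dihydropyran-4-one, the cycloaddition retron of an aldehyde and a 4-methyl-1-methoxy-3-silyloxydiene.
- Stereochemistry: C2 (R) and C3 (S) come from the salen-chromium-catalysed endo cycloaddition of the Z enol ether. The benzylic centre (R) comes from iminium catalysis with a diarylprolinol silyl ether. After step 3 only pyridine and buffered amine or acid conditions are used, to protect C3.

Key step: step 3

Remark on numbering: chroman-4-one numbering (O1, C2, C3, C4, C4a, C5–C8, C8a) is used for the target and the bicyclic and tricyclic intermediates; C5 and C6 of the dihydropyranone become C4a and C8a; ring A is the benzene ring, ring B the pyranone ring, ring C the lactol/lactone ring on O7/C8.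

Assumption: the (S,S)-salen ligand is taken as the one that leaves the Si face of chromium-bound acetaldehyde open (giving 2R), and the (S)-prolinol silyl ether as the one that gives the R benzylic centre; if either sense proved opposite, the mirror-image catalyst would be used with no other change.

**Route**

Step 1
Reactants: 1 (E)-4-methoxybut-3-en-2-one; 2 iodomethane
Product: 4 (E)-1-methoxypent-1-en-3-one, via lithium enolate 3 (not isolated)
Conditions: LiN(iPr)2, THF, −78 °C; then MeI, −78 → 0 °C
Reagents that add atoms: none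
Why: Kinetic deprotonation of the vinylogous ester at its α' methyl group and C-methylation of the lithium enolate (enolate alkylation of the Stork–Danheiser type) should add the one carbon needed without touching the enol ether.

Step 2
Reactants: 4 (E)-1-methoxypent-1-en-3-one
Product: 5 (1E,3Z)-1-methoxy-3-(trimethylsilyloxy)penta-1,3-diene
Conditions: Me3SiOTf, Et3N, Et2O, 0 °C
Reagents that add atoms: trimethylsilyl trifluoromethanesulfonate, C[Si](C)(C)OS(=O)(=O)C(F)(F)F
Why: Soft enolisation and O-silylation of the ethyl ketone (silyl enol ether formation) should favour the Z enol ether, which places the C4 methyl on the outside of the diene as the cis outcome of step 3 requires.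

Step 3
Reactants: 5 (1E,3Z)-1-methoxy-3-(trimethylsilyloxy)penta-1,3-diene; 6 acetaldehyde
Product: 8 (2R,3S)-2,3-dimethyl-2,3-dihydro-4H-pyran-4-one, via silyloxy dihydropyran cycloadduct 7 (not isolated)
Conditions: (S,S)-(salen)CrBF4 (3 mol%; salen = N,N'-bis(3,5-di-tert-butylsalicylidene)cyclohexane-1,2-diamine dianion, trivalent chromium), 4 Å molecular sieves, tBuOMe, −30 °C; then CF3CO2H (cat.), CH2Cl2, 0 °C
Reagents that add atoms: none
Why: Acetaldehyde binds through its carbonyl oxygen to the cationic trivalent chromium centre and the diene adds in a concerted, asynchronous [4+2] cycloaddition that forms C2–C3 and O1–C6 (the later O1–C8a) together; the closest known reaction type is the (salen)Cr-catalysed hetero-Diels–Alder reaction of 1-methoxy-3-silyloxybutadienes with aldehydes and the endo-selective Lewis acid version with 4-methyl dienes. Ring B is closed by cycloaddition, both ring bonds arising in the same step, and catalytic CF3CO2H then expels Me3SiOMe from cycloadduct 7 (whose acetal centre is thereby lost) to give the enone. C3 is set relative to C2 by the endo position of the aldehyde methyl combined with the Z enol ether (C4 methyl outside), which puts the two methyls cis. The absolute configuration at C2 comes from the salen ligand, which leaves one face of the bound aldehyde open (the Si face is needed for 2R). The step needs the pericyclic pathway to win over a stepwise Mukaiyama aldol route, which would erode the cis preference; the weakly Lewis acidic chromium complex, the low temperature and a geometrically pure Z diene should secure this, and the acid treatment is kept short and cold so that C3 is not epimerised.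

Step 4
Reactants: 8 (2R,3S)-2,3-dimethyl-2,3-dihydro-4H-pyran-4-one
Product: 10 (2R,3S)-2,3-dimethyl-5-(phenylsulfanyl)-2,3-dihydro-4H-pyran-4-one, via chloro sulfide adduct 9 (not isolated)
Conditions: PhSSPh, SO2Cl2, CH2Cl2, 0 °C (gives PhSCl); then 8, −78 °C; then pyridine, −78 → 0 °C
Reagents that add atoms: benzenesulfenyl chloride, ClSc1ccccc1 (made in the flask from diphenyl disulfide, c1ccc(SSc2ccccc2)cc1, and SO2Cl2, O=S(=O)(Cl)Cl)
Why: Electrophilic sulfenylation by addition–elimination: PhSCl adds across the enol ether (sulfur to the nucleophilic C5, chloride to C6) and pyridine removes HCl from the α-thio ketone to restore the vinylogous ester, the weak base being chosen to leave C3 untouched.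

Step 5
Reactants: 10 (2R,3S)-2,3-dimethyl-5-(phenylsulfanyl)-2,3-dihydro-4H-pyran-4-one
Product: 11 (2R,3S)-2,3-dimethyl-5-(phenylsulfinyl)-2,3-dihydro-4H-pyran-4-one (both configurations at sulfur)
Conditions: mCPBA (1.0 equiv), CH2Cl2, −78 → −40 °C
Reagents that add atoms: mCPBA (3-chloroperoxybenzoic acid), OOC(=O)c1cccc(Cl)c1
Why: Sulfide-to-sulfoxide oxidation with one equivalent of peracid should be chemoselective because the electron-poor C5=C6 bond is inert to mCPBA; both sulfur epimers serve, since sulfur is removed in step 9.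

Step 6
Reactants: 12 methyl 3-oxobutanoate; 13 1-bromo-3-methylbut-2-ene
Product: 14 methyl 2-acetyl-5-methylhex-4-enoate (racemic)
Conditions: K2CO3, acetone, reflux
Reagents that add atoms: none
Why: C-alkylation of the β-keto ester enolate with an allylic bromide (acetoacetic ester alkylation) places the prenyl group on the carbon that becomes C6 of ring A; one equivalent of bromide limits dialkylation.

Step 7
Reactants: 14 methyl 2-acetyl-5-methylhex-4-enoate
Product: 15 methyl 5-methyl-2-[1-(trimethylsilyloxy)ethylidene]hex-4-enoate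
Conditions: Me3SiCl, Et3N, toluene, 23 °C
Reagents that add atoms: chlorotrimethylsilane, C[Si](C)(C)Cl
Why: O-silylation of the enolised β-keto ester (silyl enol ether formation) is the first stage of the standard two-stage preparation of 1,3-bis(silyloxy)dienes.

Step 8
Reactants: 15 methyl 5-methyl-2-[1-(trimethylsilyloxy)ethylidene]hex-4-enoate
Product: 17 1-methoxy-2-(3-methylbut-2-enyl)-1,3-bis(trimethylsilyloxy)buta-1,3-diene, via lithium dienolate 16 (not isolated)
Conditions: LiN(iPr)2, THF, −78 °C; then Me3SiCl, −78 → 0 °C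
Reagents that add atoms: chlorotrimethylsilane, C[Si](C)(C)Cl
Why: γ-Deprotonation of the silyloxy enoate and O-silylation of the resulting dienolate (silyl ketene acetal formation) should give the 1,1,3-trioxygenated diene that carries the prenyl group at its C2.

Step 9
Reactants: 11 (2R,3S)-2,3-dimethyl-5-(phenylsulfinyl)-2,3-dihydro-4H-pyran-4-one; 17 1-methoxy-2-(3-methylbut-2-enyl)-1,3-bis(trimethylsilyloxy)buta-1,3-diene
Product: 20 (2R,3S)-5,7-dihydroxy-2,3-dimethyl-6-(3-methylbut-2-enyl)chroman-4-one, via sulfinyl cycloadduct 18 (not isolated), via 7-O-silyl chromanone 19 (not isolated)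
Conditions: 17 (2.5 equiv), toluene, 23 → 60 °C; then 1 M HCl, THF, 0 °C
Reagents that add atoms: none
Why: Diels–Alder benzannulation with sulfoxide elimination, as known for sulfinyl-activated cyclic enones and quinones with oxygenated dienes: the nucleophilic CH2 terminus of the diene bonds to C6 of the sulfinyl enone (C8a) and the ketene acetal carbon to C5 (C4a); the cis H-8a/sulfinyl pair of the adduct allows thermal syn-elimination of PhSOH, loss of Me3SiOMe and enolisation aromatise ring A, dilute acid removes the 7-O-silyl group, and the prenyl group ends up at C6 with no regiochemical choice, while C2 and C3 are not involved.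

Step 10
Reactants: 20 (2R,3S)-5,7-dihydroxy-2,3-dimethyl-6-(3-methylbut-2-enyl)chroman-4-one; 21 (E)-hex-2-enal
Product: 23 (2R,3S,10R)-5,8-dihydroxy-2,3-dimethyl-6-(3-methylbut-2-enyl)-10-propyl-2,3,9,10-tetrahydro-4H,8H-benzo[1,2-b:3,4-b']dipyran-4-one (ring C lactol, both anomers), via hydroxy aldehyde 22 (not isolated)
Conditions: (S)-2-[diphenyl(trimethylsilyloxy)methyl]pyrrolidine (20 mol%), PhCO2H (20 mol%), toluene, 0 → 23 °C
Reagents that add atoms: none
Why: Iminium-catalysed enantioselective Friedel–Crafts alkylation of an electron-rich phenol with an enal: C8, the only free ring position and activated by O1, 5-OH and 7-OH, should add to the β-carbon of the hexenal iminium ion on the face left open by the diphenyl(silyloxy)methyl group (expected R), and 7-OH traps the aldehyde as the lactol.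

Step 11
Reactants: 23 ring C lactol
Product: 24 (2R,3S,10R)-5-hydroxy-2,3-dimethyl-6-(3-methylbut-2-enyl)-10-propyl-2,3,9,10-tetrahydro-4H,8H-benzo[1,2-b:3,4-b']dipyran-4,8-dione (ring C lactone)
Conditions: pyridinium chlorochromate (C5H5NH)[CrO3Cl], NaOAc, 4 Å molecular sieves, CH2Cl2, 0 → 23 °C
Reagents that add atoms: none
Why: Lactol-to-lactone oxidation with buffered chlorochromate is the usual follow-up for such chroman-2-ols; the hydrogen-bonded 5-OH, the prenyl alkene and the stereocentres should tolerate the buffered, non-basic conditions.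

Step 12
Reactants: 24 ring C lactone
Product: 25 methyl (3R)-3-[(2R,3S)-5,7-dihydroxy-2,3-dimethyl-6-(3-methylbut-2-enyl)-4-oxochroman-8-yl]hexanoate (target)
Conditions: MeOH, camphor-10-sulfonic acid (10 mol%), 23 °C; NaHCO3 quench before concentration
Reagents that add atoms: methanol, CO
Why: Acid-catalysed transesterification of the aryl ester in methanol as solvent should open ring C to the methyl ester and free 7-OH; mild acid at room temperature spares the prenyl group and avoids the base-induced cis-to-trans epimerisation at C3.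

**Compound list**

1 | (E)-4-methoxybut-3-en-2-one | CO/C=C/C(C)=O | starting material
2 | iodomethane | CI | starting material
3 | lithium (E)-4-methoxybuta-1,3-dien-2-olate (kinetic enolate of 1, formed in the flask) | C=C(O[Li])/C=C/OC | intermediate
4 | (E)-1-methoxypent-1-en-3-one | CCC(=O)/C=C/OC | intermediate
5 | (1E,3Z)-1-methoxy-3-(trimethylsilyloxy)penta-1,3-diene | CO/C=C/C(O[Si](C)(C)C)=C/C | intermediate
6 | acetaldehyde | CC=O | starting material
7 | (2R,5S,6R)-2-methoxy-5,6-dimethyl-4-(trimethylsilyloxy)-5,6-dihydro-2H-pyran (all-cis endo cycloadduct, formed in the flask) | CO[C@@H]1O[C@H](C)[C@H](C)C(O[Si](C)(C)C)=C1 | intermediate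
8 | (2R,3S)-2,3-dimethyl-2,3-dihydro-4H-pyran-4-one | C1=CO[C@H](C)[C@H](C)C1=O | intermediate
9 | (2R,3S)-6-chloro-2,3-dimethyl-5-(phenylsulfanyl)tetrahydro-4H-pyran-4-one (C5 and C6 not assigned, formed in the flask) | ClC1O[C@H](C)[C@H](C)C(=O)C1Sc1ccccc1 | intermediate
10 | (2R,3S)-2,3-dimethyl-5-(phenylsulfanyl)-2,3-dihydro-4H-pyran-4-one | C1(Sc2ccccc2)=CO[C@H](C)[C@H](C)C1=O | intermediate
11 | (2R,3S)-2,3-dimethyl-5-(phenylsulfinyl)-2,3-dihydro-4H-pyran-4-one (both configurations at sulfur) | C1(S(=O)c2ccccc2)=CO[C@H](C)[C@H](C)C1=O | intermediate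
12 | methyl 3-oxobutanoate (methyl acetoacetate) | COC(=O)CC(C)=O | starting material
13 | 1-bromo-3-methylbut-2-ene (prenyl bromide) | CC(C)=CCBr | starting material
14 | methyl 2-acetyl-5-methylhex-4-enoate (racemic) | COC(=O)C(CC=C(C)C)C(C)=O | intermediate
15 | methyl 5-methyl-2-[1-(trimethylsilyloxy)ethylidene]hex-4-enoate | COC(=O)C(CC=C(C)C)=C(C)O[Si](C)(C)C | intermediate
16 | lithium 1-methoxy-2-(3-methylbut-2-enyl)-3-(trimethylsilyloxy)buta-1,3-dien-1-olate (formed in the flask) | C=C(O[Si](C)(C)C)C(CC=C(C)C)=C(OC)O[Li] | intermediate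
17 | 1-methoxy-2-(3-methylbut-2-enyl)-1,3-bis(trimethylsilyloxy)buta-1,3-diene | C=C(O[Si](C)(C)C)C(CC=C(C)C)=C(OC)O[Si](C)(C)C | intermediate
18 | (2R,3S)-5-methoxy-2,3-dimethyl-6-(3-methylbut-2-enyl)-4a-(phenylsulfinyl)-5,7-bis(trimethylsilyloxy)-2,3,4a,5,8,8a-hexahydro-4H-chromen-4-one (C4a, C5, C8a and sulfur not assigned, formed in the flask) | C1(O[Si](C)(C)C)=C(CC=C(C)C)C(OC)(O[Si](C)(C)C)C2(S(=O)c3ccccc3)C(C1)O[C@H](C)[C@H](C)C2=O | intermediate
19 | (2R,3S)-5-hydroxy-2,3-dimethyl-6-(3-methylbut-2-enyl)-7-(trimethylsilyloxy)chroman-4-one (formed in the flask) | c1c(O[Si](C)(C)C)c(CC=C(C)C)c(O)c2c1O[C@H](C)[C@H](C)C2=O | intermediate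
20 | (2R,3S)-5,7-dihydroxy-2,3-dimethyl-6-(3-methylbut-2-enyl)chroman-4-one | c1c(O)c(CC=C(C)C)c(O)c2c1O[C@H](C)[C@H](C)C2=O | intermediate
21 | (E)-hex-2-enal | CCC/C=C/C=O | starting material
22 | (3R)-3-[(2R,3S)-5,7-dihydroxy-2,3-dimethyl-6-(3-methylbut-2-enyl)-4-oxochroman-8-yl]hexanal (formed in the flask) | CCC[C@H](CC=O)c1c(O)c(CC=C(C)C)c(O)c2c1O[C@H](C)[C@H](C)C2=O | intermediate
23 | (2R,3S,10R)-5,8-dihydroxy-2,3-dimethyl-6-(3-methylbut-2-enyl)-10-propyl-2,3,9,10-tetrahydro-4H,8H-benzo[1,2-b:3,4-b']dipyran-4-one (ring C lactol on O7/C8, both anomers at C8) | CCC[C@@H]1CC(O)Oc2c(CC=C(C)C)c(O)c3c(c21)O[C@H](C)[C@H](C)C3=O | intermediate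
24 | (2R,3S,10R)-5-hydroxy-2,3-dimethyl-6-(3-methylbut-2-enyl)-10-propyl-2,3,9,10-tetrahydro-4H,8H-benzo[1,2-b:3,4-b']dipyran-4,8-dione (ring C lactone) | CCC[C@@H]1CC(=O)Oc2c(CC=C(C)C)c(O)c3c(c21)O[C@H](C)[C@H](C)C3=O | intermediate
25 | methyl (3R)-3-[(2R,3S)-5,7-dihydroxy-2,3-dimethyl-6-(3-methylbut-2-enyl)-4-oxochroman-8-yl]hexanoate | CCC[C@H](CC(=O)OC)c1c(O)c(CC=C(C)C)c(O)c2c1O[C@H](C)[C@H](C)C2=O | target

**Step count**

Total: 12 steps. Longest linear sequence: 9 steps (1, 2, 3, 4, 5, 9, 10, 11, 12); the diene branch (6, 7, 8) joins at step 9.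

**Steps most likely to fail**

Step 9. Ring closure at the fully substituted ketene acetal carbon may lag behind the first C–C bond formation, so that the sequence stops after conjugate addition and sulfoxide elimination. The liberated sulfenic acid may add to the excess diene. Ring B may open by β-elimination of O1 during aromatisation. The fallback is a stepwise triketide assembly that sets out from 11 and 14 and comes back at 20. Keto ester 14 would be doubly deprotonated with LiN(iPr)2 (2 equiv, THF, 0 °C) to the dilithium dianion of methyl 2-acetyl-5-methylhex-4-enoate F1. Its terminal carbon would add to C6 of 11 at −78 °C to give, after NH4Cl quench, the sulfinyl tetrahydropyranone conjugate adduct F2. Warming in toluene would eliminate benzenesulfenic acid to the 6-substituted dihydropyranone keto ester F3. Mg(OMe)2 in MeOH would then close ring A by intramolecular Claisen condensation of the vinylogous ester α-carbon onto the ester, and tautomerisation gives 20. The basic steps would be kept short and cold to limit epimerisation at C3.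

Step 10. The hydrogen-bonded acylphloroglucinol nucleus may be too weak a nucleophile for the iminium ion. 1,2-Addition with dehydration to a 2H-chromene may compete. Facial selectivity may be eroded, and the amine may epimerise C3. The fallback replaces catalyst control by an achiral Lewis acid annulation with separation of epimers; it sets out from 20 and comes back at 24. Butanal and 2,2-dimethyl-1,3-dioxane-4,6-dione would be condensed (Knoevenagel) to 5-butylidene-2,2-dimethyl-1,3-dioxane-4,6-dione F4. Under Yb(OTf)3 in MeNO2, C8 of 20 would add to it in a Friedel–Crafts conjugate addition to give the dioxanedione adduct F5. Attack of 7-OH on a ring carbonyl with loss of acetone would give the carboxy lactone F6. Decarboxylation of F6 would give 24 together with its benzylic epimer, the (10S)-lactone F7, which would be removed by preparative HPLC.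

Step 3. The reaction may leak into the stepwise Mukaiyama aldol manifold, which lowers the cis preference. Face discrimination may be modest with so small an aldehyde, and the volatile product may be lost on evaporation. The fallback replaces the cycloaddition by a reagent-controlled syn aldol addition and cyclisation; it sets out from 4 and 6 and comes back at 8. Ketone 4 would be enolised with Ipc2BOTf and iPr2NEt in CH2Cl2 at −78 °C (Ipc = isopinocampheyl, drawn here as derived from (+)-α-pinene; the antipodal reagent would be used if the sense of induction required it) to the Z boron enolate, (1E,3Z)-1-methoxypenta-1,3-dien-3-yl diisopinocampheylborinate F8. Addition to 6 would give the boron aldolate F9. Oxidative work-up with H2O2 at pH 7 would release the syn aldol (4S,5R,E)-5-hydroxy-1-methoxy-4-methylhex-1-en-3-one F10. Catalytic CF3CO2H in CH2Cl2 would then close ring B by oxa-Michael addition and loss of methanol to give 8.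

**Further compounds**

F1 | step 9 | dilithium dianion of methyl 2-acetyl-5-methylhex-4-enoate | C=C(O[Li])C(CC=C(C)C)=C(OC)O[Li]
F2 | step 9 | methyl 4-[(2R,3S)-2,3-dimethyl-4-oxo-5-(phenylsulfinyl)tetrahydro-2H-pyran-6-yl]-2-(3-methylbut-2-enyl)-3-oxobutanoate (other centres not assigned) | COC(=O)C(CC=C(C)C)C(=O)CC1O[C@H](C)[C@H](C)C(=O)C1S(=O)c1ccccc1
F3 | step 9 | methyl 4-[(2R,3S)-2,3-dimethyl-4-oxo-3,4-dihydro-2H-pyran-6-yl]-2-(3-methylbut-2-enyl)-3-oxobutanoate | COC(=O)C(CC=C(C)C)C(=O)CC1=CC(=O)[C@@H](C)[C@@H](C)O1
F4 | step 10 | 5-butylidene-2,2-dimethyl-1,3-dioxane-4,6-dione | CCCC=C1C(=O)OC(C)(C)OC1=O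
F5 | step 10 | 5-{1-[(2R,3S)-5,7-dihydroxy-2,3-dimethyl-6-(3-methylbut-2-enyl)-4-oxochroman-8-yl]butyl}-2,2-dimethyl-1,3-dioxane-4,6-dione (both benzylic epimers) | CCCC(C1C(=O)OC(C)(C)OC1=O)c1c(O)c(CC=C(C)C)c(O)c2c1O[C@H](C)[C@H](C)C2=O
F6 | step 10 | (2R,3S)-5-hydroxy-2,3-dimethyl-6-(3-methylbut-2-enyl)-4,8-dioxo-10-propyl-2,3,9,10-tetrahydro-4H,8H-benzo[1,2-b:3,4-b']dipyran-9-carboxylic acid (C9 and C10 not assigned) | CCCC1C(C(=O)O)C(=O)Oc2c(CC=C(C)C)c(O)c3c(c21)O[C@H](C)[C@H](C)C3=O
F7 | step 10 | (2R,3S,10S)-5-hydroxy-2,3-dimethyl-6-(3-methylbut-2-enyl)-10-propyl-2,3,9,10-tetrahydro-4H,8H-benzo[1,2-b:3,4-b']dipyran-4,8-dione (benzylic epimer of 24) | CCC[C@H]1CC(=O)Oc2c(CC=C(C)C)c(O)c3c(c21)O[C@H](C)[C@H](C)C3=O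
F8 | step 3 | (1E,3Z)-1-methoxypenta-1,3-dien-3-yl diisopinocampheylborinate | CO/C=C/C(OB([C@@H]1C[C@@H]2C[C@H]([C@H]1C)C2(C)C)[C@@H]1C[C@@H]2C[C@H]([C@H]1C)C2(C)C)=C/C
F9 | step 3 | (4S,5R,E)-5-(diisopinocampheylboryloxy)-1-methoxy-4-methylhex-1-en-3-one | CO/C=C/C(=O)[C@@H](C)[C@@H](C)OB([C@@H]1C[C@@H]2C[C@H]([C@H]1C)C2(C)C)[C@@H]1C[C@@H]2C[C@H]([C@H]1C)C2(C)C
F10 | step 3 | (4S,5R,E)-5-hydroxy-1-methoxy-4-methylhex-1-en-3-one | CO/C=C/C(=O)[C@@H](C)[C@@H](C)O
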